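**Strategy.** The plan rests on cutting the pyranone ring at C3–C4 and O1–C8a, which splits the target into pentatriacontan-2-one and 2,6-difluoro-4-methoxybenzoyl chloride. C8a and C5 are the two ortho positions of the C4 acyl carbon and the 7-methoxy group sits para to it, so the aroyl unit is symmetric. In one operation the methyl-side enolate is C-aroylated and the diketonate oxygen closes the ring by SNAr on either fluorine, leaving the other at C5 for exchange to hydroxyl. The ketone comes from a C30 + C5 copper-catalysed Grignard coupling; the endgame is benzyloxide SNAr and hydrogenolysis.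

Key step: step 4

Remark: the target has no stereocentre, so no stereocontrol is needed; 2-(3-chloropropyl)-2-methyl-1,3-dioxolane (the ethylene ketal of 5-chloropentan-2-one) is taken as a catalogue compound.

**Step 1**
Reactants: 1 1-triacontanol
Product: 2 1-bromotriacontane
Conditions: CBr4, PPh3, CH2Cl2–THF, 0 → 35 °C
Reagents that add atoms: carbon tetrabromide, BrC(Br)(Br)Br
Why: The Appel reaction converts the unhindered primary alcohol into the bromide by SN2 displacement of an alkoxyphosphonium ion under neutral conditions, so neither rearrangement nor elimination is expected.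

**Step 2**
Reactants: 3 2-(3-chloropropyl)-2-methyl-1,3-dioxolane; 2 1-bromotriacontane
Product: 6 pentatriacontan-2-one, via Grignard reagent 4 (not isolated), via dioxolane 5 (not isolated)
Conditions: Mg, BrCH2CH2Br (cat.), THF, reflux; then 2, Li2CuCl4 (3 mol %), THF, 0 → 30 °C; then 2 M HCl, THF, 55 °C
Reagents that add atoms: water, O
Why: Magnesium insertion into the primary chloride gives a Grignard reagent that tolerates its own acetal, its copper-catalysed sp3–sp3 cross-coupling with a primary bromide is standard for long chains, and the aqueous acid quench hydrolyses the acetal to the methyl ketone.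

**Step 3**
Reactants: 7 2,6-difluoro-4-methoxybenzoic acid
Product: 8 2,6-difluoro-4-methoxybenzoyl chloride
Conditions: (COCl)2, DMF (cat.), CH2Cl2, 0 °C → rt
Reagents that add atoms: oxalyl chloride, O=C(Cl)C(Cl)=O
Why: Vilsmeier-type activation by oxalyl chloride and catalytic DMF turns the benzoic acid into its chloride with only gaseous co-products, and the aryl fluorides and the methyl ether are inert.

**Step 4**
Reactants: 6 pentatriacontan-2-one; 8 2,6-difluoro-4-methoxybenzoyl chloride
Product: 10 5-fluoro-7-methoxy-2-tritriacontyl-4H-chromen-4-one, via diketone 9 (not isolated)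
Conditions: LiHMDS (2.1 equiv), THF–toluene, −40 °C (6 added as a warm solution, inverse addition); 8 (1.05 equiv), −60 → 0 °C; 1 M HCl work-up; then K2CO3, DMF–toluene, 90 °C
Reagents that add atoms: none
Why: Adding ketone 6 to an excess of the hindered amide removes a methyl proton irreversibly, and the terminal lithium enolate attacks the acid chloride at carbon through a tetrahedral intermediate that loses chloride (C3–C4), the second equivalent of base at once converting diketone 9 into its chelated enolate so that it is not acylated again. With carbonate in hot DMF the enolate oxygen on the alkyl side adds to the fluorine-bearing carbon ortho to the aroyl carbonyl, giving a Meisenheimer anion stabilised by that carbonyl, and loss of fluoride forms O1–C8a. The closest known reaction type is the acylation of ketone enolates with 2-fluorobenzoyl chlorides followed by intramolecular SNAr, an established entry to chromones and 4-quinolones. The pyranone ring closes as a six-membered ring by oxygen attack on an sp2 carbon (addition–elimination, 6-exo-trig if the C8a=C8 bond is taken as the acceptor), the only feasible mode because attack by the central carbon would give a four-membered ring. No stereocentre is formed. The step needs acylation at carbon of the methyl-side enolate, which the bulky base, the inverse addition at low temperature and the lithium counter-ion in a weakly polar medium should secure, whereas the site of ring closure needs no control because the two C–F carbons of the symmetric aroyl ring are equivalent.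

**Step 5**
Reactants: 10 5-fluoro-7-methoxy-2-tritriacontyl-4H-chromen-4-one
Product: 11 5-(benzyloxy)-7-methoxy-2-tritriacontyl-4H-chromen-4-one
Conditions: BnOH (3 equiv), NaH (1.5 equiv), THF; then 10, THF–DMF, 0 → 60 °C
Reagents that add atoms: benzyl alcohol, OCc1ccccc1
Why: The C5 fluorine is ortho to the C4 carbonyl and meta to both O1 and the 7-methoxy group, so benzyl alkoxide should displace it by SNAr through a carbonyl-stabilised Meisenheimer anion, while alkoxide addition at C2 is reversible and the excess alcohol keeps the CH2 next to C2 from staying deprotonated.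

**Step 6**
Reactants: 11 5-(benzyloxy)-7-methoxy-2-tritriacontyl-4H-chromen-4-one
Product: 12 5-hydroxy-7-methoxy-2-tritriacontyl-4H-chromen-4-one
Conditions: H2 (1 atm), 10 % Pd/C, THF–EtOAc, 35 °C
Reagents that add atoms: none
Why: Hydrogenolysis of the benzyl aryl ether over palladium should free the C5 phenol well before the vinylogous-ester C2=C3 bond is reduced, so the reaction is stopped once the ether is consumed.

**Compound list**
1 | 1-triacontanol | CCCCCCCCCCCCCCCCCCCCCCCCCCCCCCO | starting material
2 | 1-bromotriacontane | CCCCCCCCCCCCCCCCCCCCCCCCCCCCCCBr | intermediate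
3 | 2-(3-chloropropyl)-2-methyl-1,3-dioxolane | CC1(CCCCl)OCCO1 | starting material
4 | [3-(2-methyl-1,3-dioxolan-2-yl)propyl]magnesium chloride | CC1(CCC[Mg]Cl)OCCO1 | intermediate
5 | 2-methyl-2-tritriacontyl-1,3-dioxolane | CCCCCCCCCCCCCCCCCCCCCCCCCCCCCCCCCC1(C)OCCO1 | intermediate
6 | pentatriacontan-2-one | CCCCCCCCCCCCCCCCCCCCCCCCCCCCCCCCCC(C)=O | intermediate
7 | 2,6-difluoro-4-methoxybenzoic acid | COc1cc(F)c(C(=O)O)c(F)c1 | starting material
8 | 2,6-difluoro-4-methoxybenzoyl chloride | COc1cc(F)c(C(Cl)=O)c(F)c1 | intermediate
9 | 1-(2,6-difluoro-4-methoxyphenyl)hexatriacontane-1,3-dione | CCCCCCCCCCCCCCCCCCCCCCCCCCCCCCCCCC(=O)CC(=O)c1c(F)cc(OC)cc1F | intermediate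
10 | 5-fluoro-7-methoxy-2-tritriacontyl-4H-chromen-4-one | CCCCCCCCCCCCCCCCCCCCCCCCCCCCCCCCCc1cc(=O)c2c(F)cc(OC)cc2o1 | intermediate
11 | 5-(benzyloxy)-7-methoxy-2-tritriacontyl-4H-chromen-4-one | CCCCCCCCCCCCCCCCCCCCCCCCCCCCCCCCCc1cc(=O)c2c(OCc3ccccc3)cc(OC)cc2o1 | intermediate
12 | 5-hydroxy-7-methoxy-2-tritriacontyl-4H-chromen-4-one | CCCCCCCCCCCCCCCCCCCCCCCCCCCCCCCCCc1cc(=O)c2c(O)cc(OC)cc2o1 | target

**Step count.** Total: 6 steps. Longest linear sequence: 5 steps (steps 1, 2, 4, 5, 6, from 1 to 12).

**Steps most likely to fail**

Step 4. The enolate may be acylated on oxygen, may form partly on the methylene side, or the diketonate may be acylated a second time, so that little of 9 reaches the ring closure. The fallback sets out from 8 and 6. Methanolysis of 8 (MeOH, rt) gives methyl 2,6-difluoro-4-methoxybenzoate F1. A crossed Claisen condensation of 6 with F1 (NaH, THF, 60 °C) runs under equilibrating conditions, in which only C-acylation at the methyl group leads to a stable diketonate. Acidification gives diketone 9, where the route is rejoined for the carbonate-mediated closure to 10.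

Step 5. Alkoxide addition at C2 may open the pyranone ring, or deprotonation of the chain CH2 next to C2 may turn the chromone into an electron-rich dienolate and stall the substitution. The fallback sets out from 10 and uses a weakly basic oxygen nucleophile. (E)-Benzaldoxime with K2CO3 in DMF–toluene at 80 °C should give (E)-benzaldehyde O-(7-methoxy-4-oxo-2-tritriacontyl-4H-chromen-5-yl)oxime F2. Under the same conditions F2 should lose benzonitrile by base-induced elimination to give the phenoxide. After acidic work-up the route is rejoined directly at target 12, so step 6 is not needed.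

Step 2. Magnesium insertion into the chloride may be sluggish, or cross-coupling of the sparingly soluble C30 bromide may be slow enough for homocoupling and reduction of the halide to take over. The fallback sets out from 2. Alkylation of dilithiated pent-4-yn-2-ol (n-BuLi 2 equiv, THF–DMPU, −40 °C → rt) with 2 gives racemic pentatriacont-4-yn-2-ol F3. Hydrogenation (H2, Pd/C, THF) gives racemic pentatriacontan-2-ol F4. Oxidation (Dess–Martin periodinane, CH2Cl2–THF) returns to the route at ketone 6.

**Further compounds**
F1 | step 4 | methyl 2,6-difluoro-4-methoxybenzoate | COC(=O)c1c(F)cc(OC)cc1F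
F2 | step 5 | (E)-benzaldehyde O-(7-methoxy-4-oxo-2-tritriacontyl-4H-chromen-5-yl)oxime | CCCCCCCCCCCCCCCCCCCCCCCCCCCCCCCCCc1cc(=O)c2c(O/N=C/c3ccccc3)cc(OC)cc2o1
F3 | step 2 | pentatriacont-4-yn-2-ol (racemic) | CCCCCCCCCCCCCCCCCCCCCCCCCCCCCCC#CCC(C)O
F4 | step 2 | pentatriacontan-2-ol (racemic) | CCCCCCCCCCCCCCCCCCCCCCCCCCCCCCCCCC(C)O
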